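Everything rests on cutting the O2–C3 bond of the 1,2-dioxane (ring atoms O1, O2, C3–C6; C3 carries CH2CO2H, C6 carries OMe). C3 lies β to the carboxyl carbon, so this bond is the retron of a conjugate addition: an acyclic racemic 6-hydroperoxy-6-methoxy-2-enal, made by ozonolysis of a 1,1-disubstituted alkene in methanol, cyclises under chiral secondary-amine (iminium) catalysis. One operation closes the peroxide ring 6-exo-trig and sets C3 as S; oxidation in the same flask gives the acid. C6 is then equilibrated to the anomerically favoured epimer (axial OMe), and the dienyne chain is attached last by Sonogashira coupling.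

Key step: step 5

Remark on the chemistry: the hydroperoxy ketal carbon formed in step 4 is racemic and cannot be controlled at that stage, so C6 is corrected in step 6 under thermodynamic control. Dec-9-enal is taken as a purchasable material.

Step 1
Reactants: 1 (5-chloropent-1-yn-1-yl)trimethylsilane; 2 prop-2-yn-1-ol
Product: 4 2-methylidene-7-(trimethylsilyl)hept-6-yn-1-ol, via Grignard reagent 3 (not isolated)
Conditions: Mg, THF, reflux; then 2 (0.4 equiv), CuI (10 mol%), Et2O/THF, −10 °C to rt; aq. NH4Cl
Reagents that add atoms: none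
Why: Copper-catalysed anti-carbomagnesiation of the propargylic alkoxide places the alkyl group on the internal alkyne carbon through a five-membered magnesium chelate, so protonolysis should give the 2-substituted allylic alcohol.

Step 2
Reactants: 4 2-methylidene-7-(trimethylsilyl)hept-6-yn-1-ol
Product: 6 4-methylidene-9-(trimethylsilyl)non-8-ynal, via allyl vinyl ether 5 (not isolated)
Conditions: ethyl vinyl ether (excess), Hg(OAc)2 (20 mol%), reflux; concentrate; toluene, 140 °C, sealed tube
Reagents that add atoms: ethyl vinyl ether C=COCC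
Why: Mercury-catalysed transetherification followed by thermal Claisen rearrangement of the 2-substituted allyl vinyl ether should give the γ,δ-unsaturated aldehyde with the 1,1-disubstituted alkene in place, the silyl group keeping the alkyne inert toward the mercury salt.

Step 3
Reactants: 6 4-methylidene-9-(trimethylsilyl)non-8-ynal
Product: 7 (2E)-6-methylidene-11-(trimethylsilyl)undec-2-en-10-ynal
Conditions: Ph3P=CHCHO (1.2 equiv), toluene, 80 °C
Reagents that add atoms: (triphenylphosphoranylidene)acetaldehyde O=CC=P(c1ccccc1)(c1ccccc1)c1ccccc1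
Why: Wittig olefination with the stabilised formylmethylene ylide should give the E-enal, the conjugated product being much less reactive toward a second olefination than the saturated aldehyde.

Step 4
Reactants: 7 (2E)-6-methylidene-11-(trimethylsilyl)undec-2-en-10-ynal
Product: 8 (2E)-6-hydroperoxy-6-methoxy-11-(trimethylsilyl)undec-2-en-10-ynal (racemic)
Conditions: O3 (about 1 equiv, Sudan Red 7B end point), CH2Cl2/MeOH 4:1, −78 °C; N2 purge; cold concentration, quick silica chromatography
Reagents that add atoms: ozone [O-][O+]=O; methanol CO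
Why: Criegee ozonolysis in a participating solvent: ozone should add fastest to the electron-rich 1,1-dialkyl alkene, the primary ozonide splits into formaldehyde and the disubstituted carbonyl oxide, and methanol traps the latter as the methoxy hydroperoxide, while the electron-poor enal alkene and the silyl alkyne react much more slowly.

Step 5
Reactants: 8 (2E)-6-hydroperoxy-6-methoxy-11-(trimethylsilyl)undec-2-en-10-ynal (racemic)
Product: 10 2-[(3S)-6-methoxy-6-[5-(trimethylsilyl)pent-4-yn-1-yl]-1,2-dioxan-3-yl]acetic acid (C6 epimer pair), via β-peroxy aldehyde 9 (not isolated)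
Conditions: (R)-2-[diphenyl(trimethylsilyloxy)methyl]pyrrolidine (20 mol%), PhCO2H (20 mol%), toluene, 0 °C; then t-BuOH/H2O, 2-methyl-2-butene, NaH2PO4, NaClO2, 0 °C
Reagents that add atoms: sodium chlorite [Na+].[O-]Cl=O
Why: The aldehyde condenses with the chiral secondary amine to an E-iminium ion, the hydroperoxide oxygen adds to C3 (the β-carbon), and protonation and hydrolysis of the enamine release the catalyst and aldehyde 9, which is oxidised at once (Pinnick) so that it cannot revert by retro-addition. The closest known reactions are the amine-catalysed enantioselective peroxidation of enals by hydroperoxides and the base-mediated Michael ring closure of methoxy hydroperoxides onto enoates that gives 3-methoxy-1,2-dioxanes. The 1,2-dioxane closes 6-exo-trig by O–C bond formation through a chair-like transition state. C3 is set by the catalyst: the diphenyl(silyloxy)methyl group of the R-configured amine shields the Re face of C3, so the oxygen should add to the Si face and give 3S; C6 is not touched, so racemic 8 should give the two C6 epimers of the 3S series, which converge in step 6. The step needs peroxide formation to win over epoxide formation (attack of the enamine on the O–O bond), which the acid co-catalyst should secure by fast enamine protonation at low temperature. It also needs a single ring size, which the substrate secures because the three-carbon tether C4–C6 and the E-alkene leave only C3 within reach of the hydroperoxide.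

Step 6
Reactants: 10 2-[(3S)-6-methoxy-6-[5-(trimethylsilyl)pent-4-yn-1-yl]-1,2-dioxan-3-yl]acetic acid (C6 epimer pair)
Product: 11 2-[(3S,6R)-6-methoxy-6-[5-(trimethylsilyl)pent-4-yn-1-yl]-1,2-dioxan-3-yl]acetic acid
Conditions: CSA (10 mol%), MeOH (20 equiv), CH2Cl2, 0 °C to rt; chromatography, minor epimer resubmitted
Reagents that add atoms: methanol CO
Why: Acid-catalysed anomerisation of the alkoxy-1,2-dioxane (ionisation to the cyclic peroxycarbenium ion and return of methanol) equilibrates C6 alone and should favour the 3S,6R epimer, which has the methoxy group axial (anomeric effect) and both carbon substituents equatorial, while the low methanol concentration keeps Fischer esterification of the acid negligible.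

Step 7
Reactants: 11 2-[(3S,6R)-6-methoxy-6-[5-(trimethylsilyl)pent-4-yn-1-yl]-1,2-dioxan-3-yl]acetic acid
Product: 12 2-[(3S,6R)-6-methoxy-6-(pent-4-yn-1-yl)-1,2-dioxan-3-yl]acetic acid
Conditions: K2CO3 (2.5 equiv), MeOH, 0 °C to rt; aq. NaH2PO4 to pH 4
Reagents that add atoms: none
Why: Methanolysis of the alkynyl C–Si bond is a standard protodesilylation, and the carboxylate and the dialkyl peroxyketal, which has no acidic hydrogen next to the O–O bond, should survive the mild base.

Step 8
Reactants: 13 dec-9-enal
Product: 14 (1E)-1-iodoundeca-1,10-diene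
Conditions: CrCl2 (6 equiv), CHI3 (2 equiv), THF/dioxane, 0 °C to rt
Reagents that add atoms: iodoform IC(I)I
Why: Takai olefination: the geminal dichromium species formed from iodoform and divalent chromium adds to the aldehyde and eliminates to the E-vinyl iodide, leaving the terminal alkene untouched.

Step 9
Reactants: 12 2-[(3S,6R)-6-methoxy-6-(pent-4-yn-1-yl)-1,2-dioxan-3-yl]acetic acid; 14 (1E)-1-iodoundeca-1,10-diene
Product: 15 2-[(3S,6R)-6-[(6E)-hexadeca-6,15-dien-4-yn-1-yl]-6-methoxy-1,2-dioxan-3-yl]acetic acid
Conditions: Pd(PPh3)4 (5 mol%), CuI (10 mol%), Et3N (5 equiv), degassed THF, rt; aq. NaH2PO4 work-up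
Reagents that add atoms: none
Why: Sonogashira coupling of the terminal alkyne with the vinyl iodide proceeds with retention of the E geometry at room temperature, conditions under which a dialkyl peroxyketal and a carboxylate (as its ammonium salt) should be tolerated.

Compound list
1 | (5-chloropent-1-yn-1-yl)trimethylsilane | C[Si](C)(C)C#CCCCCl | starting material
2 | prop-2-yn-1-ol | C#CCO | starting material
3 | [5-(trimethylsilyl)pent-4-yn-1-yl]magnesium chloride | C[Si](C)(C)C#CCCC[Mg]Cl | intermediate
4 | 2-methylidene-7-(trimethylsilyl)hept-6-yn-1-ol | C=C(CO)CCCC#C[Si](C)(C)C | intermediate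
5 | [6-(ethenyloxymethyl)hept-6-en-1-yn-1-yl]trimethylsilane | C=COCC(=C)CCCC#C[Si](C)(C)C | intermediate
6 | 4-methylidene-9-(trimethylsilyl)non-8-ynal | O=CCCC(=C)CCCC#C[Si](C)(C)C | intermediate
7 | (2E)-6-methylidene-11-(trimethylsilyl)undec-2-en-10-ynal | O=C/C=C/CCC(=C)CCCC#C[Si](C)(C)C | intermediate
8 | (2E)-6-hydroperoxy-6-methoxy-11-(trimethylsilyl)undec-2-en-10-ynal (racemic) | O=C/C=C/CCC(OC)(OO)CCCC#C[Si](C)(C)C | intermediate
9 | 2-[(3S)-6-methoxy-6-[5-(trimethylsilyl)pent-4-yn-1-yl]-1,2-dioxan-3-yl]acetaldehyde (C6 epimer pair) | C[Si](C)(C)C#CCCCC1(OC)CC[C@@H](CC=O)OO1 | intermediate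
10 | 2-[(3S)-6-methoxy-6-[5-(trimethylsilyl)pent-4-yn-1-yl]-1,2-dioxan-3-yl]acetic acid (C6 epimer pair) | C[Si](C)(C)C#CCCCC1(OC)CC[C@@H](CC(=O)O)OO1 | intermediate
11 | 2-[(3S,6R)-6-methoxy-6-[5-(trimethylsilyl)pent-4-yn-1-yl]-1,2-dioxan-3-yl]acetic acid | C[Si](C)(C)C#CCCC[C@]1(OC)CC[C@@H](CC(=O)O)OO1 | intermediate
12 | 2-[(3S,6R)-6-methoxy-6-(pent-4-yn-1-yl)-1,2-dioxan-3-yl]acetic acid | C#CCCC[C@]1(OC)CC[C@@H](CC(=O)O)OO1 | intermediate
13 | dec-9-enal | C=CCCCCCCCC=O | starting material
14 | (1E)-1-iodoundeca-1,10-diene | I/C=C/CCCCCCCC=C | intermediate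
15 | 2-[(3S,6R)-6-[(6E)-hexadeca-6,15-dien-4-yn-1-yl]-6-methoxy-1,2-dioxan-3-yl]acetic acid | C=CCCCCCCC/C=C/C#CCCC[C@]1(OC)CC[C@@H](CC(=O)O)OO1 | target

Total step count: 9. Longest linear sequence: 8 steps (steps 1 to 7, then step 9); step 8 is a one-step side branch.

Steps most likely to fail

Step 5. What may go wrong: collapse of the peroxy-enamine onto the O–O bond (epoxide formation with loss of the peroxide), or erosion of facial selectivity through uncatalysed or reversible ring closure. The fallback sets out from 6 and returns at 10. Wittig reaction of 6 with methyl (triphenylphosphoranylidene)acetate gives methyl (2E)-6-methylidene-11-(trimethylsilyl)undec-2-en-10-ynoate F1. Ozonolysis in CH2Cl2/MeOH at −78 °C gives methyl (2E)-6-hydroperoxy-6-methoxy-11-(trimethylsilyl)undec-2-en-10-ynoate F2. Et2NH (cat.) in CF3CH2OH closes the same O2–C3 bond by the base-mediated hydroperoxide Michael addition, giving racemic methyl 2-[6-methoxy-6-[5-(trimethylsilyl)pent-4-yn-1-yl]-1,2-dioxan-3-yl]acetate F3. Kinetic resolution by enantioselective ester hydrolysis with a hydrolase (a lipase or esterase screened for the 3S ester, phosphate buffer pH 7/MTBE) should deliver acid 10 and leave methyl 2-[(3R)-6-methoxy-6-[5-(trimethylsilyl)pent-4-yn-1-yl]-1,2-dioxan-3-yl]acetate F4, which is extracted away.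

Step 6. What may go wrong: acid-induced fragmentation of the peroxide, or an equilibrium that stays too close to the starting mixture. The fallback sets out from 10 and returns at 12, replacing equilibration by separation. TMSCHN2 in toluene/MeOH gives methyl 2-[(3S)-6-methoxy-6-[5-(trimethylsilyl)pent-4-yn-1-yl]-1,2-dioxan-3-yl]acetate F5 as the C6 epimer pair. Chromatography separates methyl 2-[(3S,6R)-6-methoxy-6-[5-(trimethylsilyl)pent-4-yn-1-yl]-1,2-dioxan-3-yl]acetate F6. LiOH in THF/MeOH/H2O then cleaves the ester and the alkynylsilane in one operation to give 12.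

Step 9. What may go wrong: the free carboxylic acid ties up monovalent copper and slows the coupling, so that reduction of the O–O bond by zerovalent palladium and phosphine, or alkyne homocoupling, takes over. The fallback sets out from 12 and returns at 15, running the coupling on the protected acid. TMSCHN2 gives methyl 2-[(3S,6R)-6-methoxy-6-(pent-4-yn-1-yl)-1,2-dioxan-3-yl]acetate F7. Sonogashira coupling with 14 under the step 9 conditions gives methyl 2-[(3S,6R)-6-[(6E)-hexadeca-6,15-dien-4-yn-1-yl]-6-methoxy-1,2-dioxan-3-yl]acetate F8. LiOH in THF/H2O at 0 °C gives 15.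

Further compounds
F1 | step 5 | methyl (2E)-6-methylidene-11-(trimethylsilyl)undec-2-en-10-ynoate | COC(=O)/C=C/CCC(=C)CCCC#C[Si](C)(C)C
F2 | step 5 | methyl (2E)-6-hydroperoxy-6-methoxy-11-(trimethylsilyl)undec-2-en-10-ynoate (racemic) | COC(=O)/C=C/CCC(OC)(OO)CCCC#C[Si](C)(C)C
F3 | step 5 | methyl 2-[6-methoxy-6-[5-(trimethylsilyl)pent-4-yn-1-yl]-1,2-dioxan-3-yl]acetate (racemic, C6 epimer pair) | C[Si](C)(C)C#CCCCC1(OC)CCC(CC(=O)OC)OO1
F4 | step 5 | methyl 2-[(3R)-6-methoxy-6-[5-(trimethylsilyl)pent-4-yn-1-yl]-1,2-dioxan-3-yl]acetate (C6 epimer pair) | C[Si](C)(C)C#CCCCC1(OC)CC[C@H](CC(=O)OC)OO1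
F5 | step 6 | methyl 2-[(3S)-6-methoxy-6-[5-(trimethylsilyl)pent-4-yn-1-yl]-1,2-dioxan-3-yl]acetate (C6 epimer pair) | C[Si](C)(C)C#CCCCC1(OC)CC[C@@H](CC(=O)OC)OO1
F6 | step 6 | methyl 2-[(3S,6R)-6-methoxy-6-[5-(trimethylsilyl)pent-4-yn-1-yl]-1,2-dioxan-3-yl]acetate | C[Si](C)(C)C#CCCC[C@]1(OC)CC[C@@H](CC(=O)OC)OO1
F7 | step 9 | methyl 2-[(3S,6R)-6-methoxy-6-(pent-4-yn-1-yl)-1,2-dioxan-3-yl]acetate | C#CCCC[C@]1(OC)CC[C@@H](CC(=O)OC)OO1
F8 | step 9 | methyl 2-[(3S,6R)-6-[(6E)-hexadeca-6,15-dien-4-yn-1-yl]-6-methoxy-1,2-dioxan-3-yl]acetate | C=CCCCCCCC/C=C/C#CCCC[C@]1(OC)CC[C@@H](CC(=O)OC)OO1
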